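Assumption: labdane numbering (C1–C20) and α/β face descriptors are used; the target SMILES is read as (12Z)-6α-acetoxylabda-12,14-diene-7β,8α-diol (5S,6R,7S,8S,9R,10S), the normal labdane series.

**Retrosynthetic overview**
- Rings A and B with C5, C9 and C10 come intact from (+)-sclareolide; no carbocycle is built, only a temporary C8–O–C13 dihydropyran is formed (step 5) and opened again (step 6).
- End game: 6α-OAc and 7β-OH come from a 7-ketone (C6 enolate hydroxylation, acetylation while C7 is still a ketone, axial hydride addition).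
- Key disconnection: C13–C14 (and C13–C16) of the (12Z)-diene. The dihydropyran is lithiated at C13 (a masked acyl anion of the C13 aldehyde), a methyl 1,2-metallate shift opens the ring, and the alkenylmetal is coupled with vinyl bromide; the ring fixes the Z geometry and releases 8α-OH.
- Dihydropyran ⇐ 8-hydroxy alkyne (cycloisomerisation) ⇐ lactol plus one carbon ⇐ 7α-hydroxysclareolide ⇐ OsO4 on the Δ7 ester ⇐ sclareolide.

**Route**

Step 1
Reactants: 1 (+)-sclareolide
Product: 2 methyl 13,14,15,16-tetranorlabd-7-en-12-oate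
Conditions: conc. H2SO4, MeOH, rt, 72 h; AgNO3–silica chromatography
Reagents that add atoms: methanol CO
Why: Acid-catalysed E1 opening of the tertiary C8–O bond with concurrent Fischer esterification gives mainly the trisubstituted Δ7 alkene (the Δ8(17) and Δ8(9) isomers are removed on AgNO3–silica), and C5, C9 and C10 are untouched.

Step 2
Reactants: 2 methyl 13,14,15,16-tetranorlabd-7-en-12-oate
Product: 4 7α-hydroxysclareolide, via diol ester 3 (not isolated)
Conditions: OsO4 (2 mol %), NMO (1.5 equiv), acetone–H2O, rt; then TsOH·H2O (cat.), CH2Cl2, rt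
Reagents that add atoms: N-methylmorpholine N-oxide C[N+]1([O-])CCOCC1; water O
Why: Upjohn dihydroxylation adds both oxygens syn from the α face, opposite the axial C10 methyl, setting 7α-OH and 8α-OH (8β-CH3), and the 8α-OH then relactonises onto the C12 ester under acid to give the trans-fused γ-lactone.

Step 3
Reactants: 4 7α-hydroxysclareolide
Product: 5 8α,12-epoxy-13,14,15,16-tetranorlabdane-7α,12-diol (lactol, both C12 epimers)
Conditions: i-Bu2AlH (2.5 equiv), CH2Cl2, −78 °C; MeOH, then aqueous work-up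
Reagents that add atoms: none
Why: Partial hydride reduction of a γ-lactone stops at the lactol because the aluminium hemiacetal is stable at −78 °C, the free 7-OH only consuming one extra equivalent.

Step 4
Reactants: 5 8α,12-epoxy-13,14,15,16-tetranorlabdane-7α,12-diol
Product: 6 14,15,16-trinorlabd-12-yne-7α,8α-diol
Conditions: dimethyl (1-diazo-2-oxopropyl)phosphonate (1.5 equiv), K2CO3 (3 equiv), MeOH, 0 °C → rt
Reagents that add atoms: dimethyl (1-diazo-2-oxopropyl)phosphonate COP(=O)(OC)C(=[N+]=[N-])C(C)=O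
Why: Seyferth–Gilbert homologation with the Ohira–Bestmann reagent converts the aldehyde form of the lactol (in equilibrium under K2CO3/MeOH) into the terminal alkyne, adding C13 without touching any stereocentre.

Step 5
Reactants: 6 14,15,16-trinorlabd-12-yne-7α,8α-diol
Product: 7 8α,13-epoxy-14,15,16-trinorlabd-12-en-7α-ol
Conditions: [RhCl(cod)]2 (2.5 mol %), (4-FC6H4)3P (30 mol %), DMF, 85 °C
Reagents that add atoms: none
Why: Rh-vinylidene endo cycloisomerisation of a bis-homopropargylic alcohol (anti-Markovnikov hydroalkoxylation) lets the 8α-OH add to C13 to close the six-membered enol ether, the ring holding O8 and C11 cis across C12=C13, while the 7α-OH would need a seven-membered ring and does not compete.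

Step 6
Reactants: 7 8α,13-epoxy-14,15,16-trinorlabd-12-en-7α-ol
Product: 12 (12Z)-labda-12,14-diene-7α,8α-diol, via lithiated enol ether 8 (not isolated), via methylcuprate complex 9 (not isolated), via alkenylcopper 10 (not isolated), via alkenylzinc bromide 11 (not isolated)
Conditions: t-BuLi (2.3 equiv), THF, −78 → 0 °C; MeLi + CuBr·SMe2 (1.1 equiv each, premixed, Et2O/Me2S), −78 °C → rt; ZnBr2 (1.2 equiv), CH2=CHBr (3 equiv), Pd(PPh3)4 (5 mol %), THF, 0 °C → rt; H2O
Reagents that add atoms: methyllithium [Li]C; vinyl bromide C=CBr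
Why: t-BuLi removes the hydroxyl proton and then the C13–H of the enol ether to give an α-alkoxyalkenyllithium (a masked acyl anion of the C13 aldehyde); in the mixed methylcuprate the methyl group makes a Kocienski-type 1,2-metallate shift to C13 with inversion and expels the C8 alkoxide so that the metal ends cis to C11; Negishi-type coupling of this alkenylmetal with vinyl bromide under zerovalent palladium then proceeds with retention, joining the former aldehyde carbon to the halide carbon and giving the 12Z diene with 8α-OH set free.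

Step 7
Reactants: 12 (12Z)-labda-12,14-diene-7α,8α-diol
Product: 13 (12Z)-8α-hydroxylabda-12,14-dien-7-one
Conditions: Dess–Martin periodinane (1.5 equiv), pyridine (3 equiv), CH2Cl2, 0 °C → rt
Reagents that add atoms: none
Why: Dess–Martin oxidation converts the secondary axial 7α-OH into the ketone under near-neutral conditions that leave the tertiary 8-OH and the diene untouched and do not cleave the ketol.

Step 8
Reactants: 13 (12Z)-8α-hydroxylabda-12,14-dien-7-one
Product: 15 (12Z)-6α,8α-dihydroxylabda-12,14-dien-7-one, via potassium enolate 14 (not isolated)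
Conditions: KN(SiMe3)2 (2.3 equiv), THF, −78 °C; 2-(phenylsulfonyl)-3-phenyloxaziridine (1.5 equiv), −78 °C; AcOH quench
Reagents that add atoms: 2-(phenylsulfonyl)-3-phenyloxaziridine O=S(=O)(N1OC1c1ccccc1)c1ccccc1
Why: Davis enolate hydroxylation works here because the ketone can enolise only toward C6 (C8 is quaternary), and the oxaziridine attacks the enolate from the α face, away from the axial C10 and C4β methyls, setting the equatorial 6α-OH.

Step 9
Reactants: 15 (12Z)-6α,8α-dihydroxylabda-12,14-dien-7-one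
Product: 16 (12Z)-6α-acetoxy-8α-hydroxylabda-12,14-dien-7-one
Conditions: Ac2O (1.5 equiv), DMAP (0.1 equiv), pyridine, CH2Cl2, 0 °C → rt
Reagents that add atoms: acetic anhydride CC(=O)OC(C)=O
Why: DMAP-catalysed acylation takes the only secondary hydroxyl and leaves the hindered tertiary 8-OH free, so the acetate is fixed at O6 while C7 is still a ketone.

Step 10
Reactants: 16 (12Z)-6α-acetoxy-8α-hydroxylabda-12,14-dien-7-one
Product: 17 (12Z)-6α-acetoxylabda-12,14-diene-7β,8α-diol
Conditions: NaBH4 (1.5 equiv), CeCl3·7H2O (1.2 equiv), MeOH–THF, −40 °C; water quench at −40 °C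
Reagents that add atoms: none
Why: In this Luche-type borohydride reduction hydride adds axially from the α face, anti to the axial 8β-methyl that blocks the equatorial approach, giving the equatorial 7β-OH, and the cold, weakly basic conditions suppress 6→7 acetyl migration.

**Compound list**

1 | (+)-sclareolide (8α,12-epoxy-13,14,15,16-tetranorlabdan-12-one) | O=C1C[C@H]2[C@](C)(O1)CC[C@H]3C(C)(C)CCC[C@@]32C | starting material
2 | methyl 13,14,15,16-tetranorlabd-7-en-12-oate | COC(=O)C[C@H]1C(C)=CC[C@H]2C(C)(C)CCC[C@@]21C | intermediate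
3 | methyl 7α,8α-dihydroxy-13,14,15,16-tetranorlabdan-12-oate (not isolated) | COC(=O)C[C@H]1[C@](C)(O)[C@H](O)C[C@H]2C(C)(C)CCC[C@@]21C | intermediate
4 | 7α-hydroxysclareolide (7α-hydroxy-8α,12-epoxy-13,14,15,16-tetranorlabdan-12-one) | O=C1C[C@H]2[C@](C)(O1)[C@H](O)C[C@H]3C(C)(C)CCC[C@@]32C | intermediate
5 | 8α,12-epoxy-13,14,15,16-tetranorlabdane-7α,12-diol (lactol, C12 epimers) | OC1C[C@H]2[C@](C)(O1)[C@H](O)C[C@H]3C(C)(C)CCC[C@@]32C | intermediate
6 | 14,15,16-trinorlabd-12-yne-7α,8α-diol | C#CC[C@H]1[C@](C)(O)[C@H](O)C[C@H]2C(C)(C)CCC[C@@]21C | intermediate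
7 | 8α,13-epoxy-14,15,16-trinorlabd-12-en-7α-ol | C1=CC[C@H]2[C@](C)(O1)[C@H](O)C[C@H]3C(C)(C)CCC[C@@]32C | intermediate
8 | dilithio derivative of 7 (C13–Li, 7α-OLi; not isolated) | [Li]C1=CC[C@H]2[C@](C)(O1)[C@H](O[Li])C[C@H]3C(C)(C)CCC[C@@]32C | intermediate
9 | lithium methyl(C13-alkenyl)cuprate formed from 8 and methylcopper (not isolated) | [Li+].C[Cu-]C1=CC[C@H]2[C@](C)(O1)[C@H](O[Li])C[C@H]3C(C)(C)CCC[C@@]32C | intermediate
10 | (12Z)-13-cuprio-14,15-dinorlabd-12-ene-7α,8α-diol dilithium dialkoxide (not isolated) | [Cu]/C(C)=C\C[C@H]1[C@](C)(O[Li])[C@H](O[Li])C[C@H]2C(C)(C)CCC[C@@]21C | intermediate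
11 | (12Z)-13-(bromozincio)-14,15-dinorlabd-12-ene-7α,8α-diol dilithium dialkoxide (not isolated) | Br[Zn]/C(C)=C\C[C@H]1[C@](C)(O[Li])[C@H](O[Li])C[C@H]2C(C)(C)CCC[C@@]21C | intermediate
12 | (12Z)-labda-12,14-diene-7α,8α-diol | C=C/C(C)=C\C[C@H]1[C@](C)(O)[C@H](O)C[C@H]2C(C)(C)CCC[C@@]21C | intermediate
13 | (12Z)-8α-hydroxylabda-12,14-dien-7-one | C=C/C(C)=C\C[C@H]1[C@](C)(O)C(=O)C[C@H]2C(C)(C)CCC[C@@]21C | intermediate
14 | dipotassium 6-en-7-olate 8α-olate of 13 (not isolated) | C=C/C(C)=C\C[C@H]1[C@](C)(O[K])C(O[K])=C[C@H]2C(C)(C)CCC[C@@]21C | intermediate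
15 | (12Z)-6α,8α-dihydroxylabda-12,14-dien-7-one | C=C/C(C)=C\C[C@H]1[C@](C)(O)C(=O)[C@H](O)[C@H]2C(C)(C)CCC[C@@]21C | intermediate
16 | (12Z)-6α-acetoxy-8α-hydroxylabda-12,14-dien-7-one | C=C/C(C)=C\C[C@H]1[C@](C)(O)C(=O)[C@H](OC(C)=O)[C@H]2C(C)(C)CCC[C@@]21C | intermediate
17 | (12Z)-6α-acetoxylabda-12,14-diene-7β,8α-diol (CNP0138393.1) | C=C/C(C)=C\C[C@H]1[C@](C)(O)[C@@H](O)[C@H](OC(C)=O)[C@H]2C(C)(C)CCC[C@@]21C | target

**Step count**
Total steps: 10. Longest linear sequence: 10 (fully linear from 1).

**Steps most likely to fail, with fallbacks**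

Step 6 is the riskiest. Lithiation next to a lithium alkoxide may be slow, the 1,2-shift is slower for six-membered enol ethers and here must expel a tertiary alkoxide, and the alkenylmetal may be protonated before it couples. The fallback sets out from 7 and comes back at 12. Compound 7 is lithiated as before and the lithio species 8 is quenched with MeI to give 8α,13-epoxy-14,15-dinorlabd-12-en-7α-ol F1. F1 is then opened by nickel-catalysed C–O cross-coupling with CH2=CHMgBr (NiCl2(PPh3)2, toluene, reflux); the vinyl group replaces the ring oxygen with retention, so it ends cis to C11 and gives 12.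

Step 5 may fail because the nucleophile is a hindered tertiary alcohol and the alkyne can oligomerise. The fallback sets out from 5 and comes back at 7, bypassing the alkyne. Wittig reaction of lactol 5 with the ylide from MeOCH2PPh3Cl and KN(SiMe3)2 gives 13-methoxy-14,15,16-trinorlabd-12-ene-7α,8α-diol F2. Camphorsulfonic acid (cat.) in CH2Cl2 closes it to the mixed acetal 13-methoxy-8α,13-epoxy-14,15,16-trinorlabdan-7α-ol F3. Me3SiOTf/i-Pr2NEt eliminates the methoxy group and silylates O7 to give 7α-trimethylsilyloxy-8α,13-epoxy-14,15,16-trinorlabd-12-ene F4, and K2CO3/MeOH removes the silyl group to give 7.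

Step 8 may fail through α-ketol rearrangement of the dianion or slow oxidation at the hindered C6. The fallback sets out from 13 and comes back at 16, skipping 15. Me3SiOTf/Et3N converts 13 into (12Z)-7,8α-bis(trimethylsilyloxy)labda-6,12,14-triene F5. Pb(OAc)4 in CH2Cl2 at −40 °C acetoxylates the silyl enol ether from the α face to give (12Z)-6α-acetoxy-8α-trimethylsilyloxylabda-12,14-dien-7-one F6, and HF·pyridine in MeCN at 0 °C removes the tertiary silyl ether to give 16.

Further compounds
F1 | step 6 | 8α,13-epoxy-14,15-dinorlabd-12-en-7α-ol | CC1=CC[C@H]2[C@](C)(O1)[C@H](O)C[C@H]3C(C)(C)CCC[C@@]32C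
F2 | step 5 | 13-methoxy-14,15,16-trinorlabd-12-ene-7α,8α-diol (E/Z mixture) | COC=CC[C@H]1[C@](C)(O)[C@H](O)C[C@H]2C(C)(C)CCC[C@@]21C
F3 | step 5 | 13-methoxy-8α,13-epoxy-14,15,16-trinorlabdan-7α-ol (C13 epimers) | COC1CC[C@H]2[C@](C)(O1)[C@H](O)C[C@H]3C(C)(C)CCC[C@@]32C
F4 | step 5 | 7α-trimethylsilyloxy-8α,13-epoxy-14,15,16-trinorlabd-12-ene | C1=CC[C@H]2[C@](C)(O1)[C@H](O[Si](C)(C)C)C[C@H]3C(C)(C)CCC[C@@]32C
F5 | step 8 | (12Z)-7,8α-bis(trimethylsilyloxy)labda-6,12,14-triene | C=C/C(C)=C\C[C@H]1[C@](C)(O[Si](C)(C)C)C(O[Si](C)(C)C)=C[C@H]2C(C)(C)CCC[C@@]21C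
F6 | step 8 | (12Z)-6α-acetoxy-8α-trimethylsilyloxylabda-12,14-dien-7-one | C=C/C(C)=C\C[C@H]1[C@](C)(O[Si](C)(C)C)C(=O)[C@H](OC(C)=O)[C@H]2C(C)(C)CCC[C@@]21C
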